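**Strategy.** The upper pyran ring (ring C: O1, C2, C3, C4, C4a, C8a) is disconnected at C2–C3, together with the interflavan C4–C8 bond. The route exploits that upper C4 is benzylic to ring A and para to O7. A chiral Brønsted acid condenses a 2-vinylphenol with 3,4-bis(benzyloxy)benzaldehyde; the O-aryl oxocarbenium ion (O1=C2) is attacked by the vinyl terminus (C3) and ring C closes. The unveiled C4 cation is intercepted in the same flask by C8 of benzylated (+)-catechin, trans to the C2 aryl group. Three simple components, a styrene, an aldehyde and a flavan-3-ol, thus give the whole protected skeleton; hydrogenolysis ends the synthesis.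

Key step: step 3

Remark: compounds 1, 3 and 5 are taken as commercial. Flavan numbering is used throughout (B-ring positions primed). Intermediate 7 carries no C4 descriptor because both C4 epimers ionise to the same cation. The configuration of the acid in step 3 is not assigned in advance: which antipode leads to the 2S series must be fixed in the first run, and a wrong C2 shows up as a diastereomer because 4 is enantiopure.

**Step 1**
Reactants: 1 4-(benzyloxy)-2-hydroxybenzaldehyde
Product: 2 5-(benzyloxy)-2-vinylphenol
Conditions: Ph3PCH3Br (1.3 equiv), KOtBu (2.5 equiv), THF, 0 °C to rt; AcOH quench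
Reagents that add atoms: methyltriphenylphosphonium bromide, C[P+](c1ccccc1)(c1ccccc1)c1ccccc1.[Br-]
Why: Wittig methylenation; the non-stabilised ylide adds to the aldehyde of the potassium phenoxide (hence the extra base) and the oxaphosphetane collapses to the terminal alkene, with no stereocentre formed.

**Step 2**
Reactants: 3 (+)-catechin, (2R,3S)
Product: 4 5,7,3',4'-tetra-O-benzyl-(+)-catechin
Conditions: BnBr (4.2 equiv), K2CO3 (4.5 equiv), DMF, 0 °C to rt
Reagents that add atoms: benzyl bromide, BrCc1ccccc1
Why: Williamson etherification of the four phenols with a carbonate base should leave the secondary 3-OH free and does not touch C2 or C3, so the (2R,3S) configuration is carried through unchanged.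

**Step 3**
Reactants: 2 5-(benzyloxy)-2-vinylphenol; 5 3,4-bis(benzyloxy)benzaldehyde; 4 5,7,3',4'-tetra-O-benzyl-(+)-catechin
Product: 8 (2S,4R)-7-benzyloxy-2-[3,4-bis(benzyloxy)phenyl]chroman-4-yl-(4→8)-5,7,3',4'-tetra-O-benzyl-(+)-catechin (hepta-O-benzyl dimer), via oxocarbenium ion 6 (not isolated), via flavan-4-ol 7 (not isolated)
Conditions: IDPi acid (confined imidodiphosphorimidate with 3,3'-diaryl-BINOL units and N-triflyl groups, 5 mol%, enantiomer as required for the 2S series), CHCl3, −40 °C; then 4 (2.5 equiv), TMSOTf (10 mol%), CH2Cl2, −78 to −30 °C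
Reagents that add atoms: none
Why: Proposed new method: the strong chiral acid condenses phenol 2 with aldehyde 5 to the O-aryl oxocarbenium ion 6 (O1=C2), held as a contact ion pair with the confined anion; the vinyl terminus (C3) attacks C2 in a Prins cyclisation, and the resulting C4 benzylic cation, stabilised by the para 7-benzyloxy group and by O1, is first parked as flavan-4-ol 7 by the water just released, then re-ionised by TMSOTf and captured by C8 of 4 in a Friedel–Crafts alkylation. The closest known reaction types are the imidodiphosphorimidate-catalysed asymmetric Prins cyclisation of aldehydes with homoallylic alcohols (here the hydroxyl is phenolic and two ring carbons are aromatic, which has not been shown), the Prins–Friedel–Crafts cascade of tetrahydropyran synthesis, and the Lewis-acid coupling of 4-oxygenated flavans with benzylated catechin used for procyanidins. Ring C closes in 6-endo-trig mode at C2–C3; a 5-exo closure would give a primary cation, and oxonia-Cope scrambling is blocked because C4a–C8a is an aromatic bond. C2 (S) is set by the catalyst, which shields one face of the oxocarbenium ion in a chair-like transition state with the B-ring aryl pseudo-equatorial; C4 (R) is set by the substrate, since the nucleophile adds pseudo-axially to the half-chair cation on the face anti to the equatorial C2 aryl, giving the 2,4-trans (4β) bond. The step needs enantioface selectivity at C2 (catalyst), 2,4-trans selectivity (C2 aryl) and C8-over-C6 regioselectivity on 4 (C8, flanked by O1 and 7-OBn, is the more nucleophilic site and the usual one in 4→8 couplings).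

**Step 4**
Reactants: 8 hepta-O-benzyl dimer
Product: 9 (2S,4R)-2-(3,4-dihydroxyphenyl)-7-hydroxychroman-4-yl-(4→8)-(+)-catechin (target)
Conditions: H2 (1 atm), Pd(OH)2/C, THF/MeOH/H2O, rt
Reagents that add atoms: none
Why: Hydrogenolysis of the seven aryl benzyl ethers over palladium dihydroxide on carbon; under neutral conditions the cyclic C2–O1 bonds and the diarylmethine C4–C8 bond should not be cleaved, so all four stereocentres persist.

**Compound list**
1 | 4-(benzyloxy)-2-hydroxybenzaldehyde | O=Cc1ccc(OCc2ccccc2)cc1O | starting material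
2 | 5-(benzyloxy)-2-vinylphenol | C=Cc1ccc(OCc2ccccc2)cc1O | intermediate
3 | (+)-catechin, (2R,3S) | O[C@H]1Cc2c(O)cc(O)cc2O[C@@H]1c1ccc(O)c(O)c1 | starting material
4 | 5,7,3',4'-tetra-O-benzyl-(+)-catechin, (2R,3S), 3-OH free | O[C@H]1Cc2c(OCc3ccccc3)cc(OCc3ccccc3)cc2O[C@@H]1c1ccc(OCc2ccccc2)c(OCc2ccccc2)c1 | intermediate
5 | 3,4-bis(benzyloxy)benzaldehyde | O=Cc1ccc(OCc2ccccc2)c(OCc2ccccc2)c1 | starting material
6 | O-[5-(benzyloxy)-2-vinylphenyl] oxocarbenium ion of 5 (cation, chiral anion as counter-ion) | C=Cc1ccc(OCc2ccccc2)cc1[O+]=Cc1ccc(OCc2ccccc2)c(OCc2ccccc2)c1 | intermediate (not isolated)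
7 | (2S)-7-(benzyloxy)-2-[3,4-bis(benzyloxy)phenyl]chroman-4-ol, C4 epimers | OC1C[C@@H](c2ccc(OCc3ccccc3)c(OCc3ccccc3)c2)Oc2cc(OCc3ccccc3)ccc12 | intermediate (not isolated)
8 | hepta-O-benzyl dimer: upper (2S,4R)-2,4-trans flavan joined C4→C8 to (2R,3S)-tetra-O-benzylcatechin | c1ccccc1COc1ccc2c(c1)O[C@H](c1ccc(OCc3ccccc3)c(OCc3ccccc3)c1)C[C@H]2c1c(OCc3ccccc3)cc(OCc3ccccc3)c2c1O[C@H](c1ccc(OCc3ccccc3)c(OCc3ccccc3)c1)[C@@H](O)C2 | intermediate
9 | CNP0227165.4: (2S,4R)-3',4',7-trihydroxyflavan-(4β→8)-(+)-catechin | Oc1ccc2c(c1)O[C@H](c1ccc(O)c(O)c1)C[C@H]2c1c(O)cc(O)c2c1O[C@H](c1ccc(O)c(O)c1)[C@@H](O)C2 | target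

**Total step count:** 4
**Longest linear sequence:** 3 steps (1 → 2 → 8 → 9; the branch 3 → 4 joins at step 3)

**Steps most likely to fail**

1. Step 3 (proposed new method). Two processes threaten it: cationic oligomerisation of the electron-rich styrene by the strong acid before the oxocarbenium ion is formed, and poor enantioface discrimination at C2, which would give 2-epimeric dimers. The fallback uses known chemistry, sets out from 5 and returns at 7. Claisen–Schmidt condensation of 5 with commercial 1-[4-(benzyloxy)-2-hydroxyphenyl]ethanone (CC(=O)c1ccc(OCc2ccccc2)cc1O; KOH, EtOH, rt) should give the (E)-2'-hydroxychalcone F1. NaOAc in refluxing EtOH should close it by oxa-Michael addition to racemic 7,3',4'-tri-O-benzylflavanone F2. Kinetic resolution by transfer hydrogenation with RuCl[(S,S)-TsDPEN](p-cymene), HCO2H/Et3N, stopped near half conversion, is expected to reduce the 2S ketone to the (2S,4S)-cis epimer of 7. It leaves the (2R)-flavanone F3, which base re-racemises through the chalcone for recycling. Isolated 7 is then coupled with 4 under TMSOTf as in the second stage of step 3 to give 8.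

2. Step 4. Incomplete removal of seven benzyl groups, together with air oxidation of the catechol rings during isolation, may make the polar nonaphenol hard to purify. The fallback sets out from 8 and returns at 9. The crude hydrogenolysis mixture is filtered under argon and acetylated at once (Ac2O, pyridine, DMAP) to the nona-acetate F4. F4 is stable and can be purified on silica. Degassed K2CO3/MeOH at 0 °C, followed by acidic resin, should then release 9.

3. Step 1. The free vinylphenol may oligomerise under acid or heat during work-up and chromatography. The fallback sets out from 1 and returns at 2. Silylation (TBSCl, imidazole, DMF) gives the silyl ether aldehyde F5. Wittig methylenation (Ph3PCH3Br, KOtBu, THF, 0 °C) gives the storable silyl-protected styrene F6. Buffered fluoride (TBAF/AcOH, THF, 0 °C) liberates 2 just before step 3.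

**Further compounds**
F1 | step 3 | (E)-1-[4-(benzyloxy)-2-hydroxyphenyl]-3-[3,4-bis(benzyloxy)phenyl]prop-2-en-1-one | O=C(/C=C/c1ccc(OCc2ccccc2)c(OCc2ccccc2)c1)c1ccc(OCc2ccccc2)cc1O
F2 | step 3 | racemic 7-(benzyloxy)-2-[3,4-bis(benzyloxy)phenyl]chroman-4-one | O=C1CC(c2ccc(OCc3ccccc3)c(OCc3ccccc3)c2)Oc2cc(OCc3ccccc3)ccc12
F3 | step 3 | (2R)-7-(benzyloxy)-2-[3,4-bis(benzyloxy)phenyl]chroman-4-one (unreacted enantiomer) | O=C1C[C@H](c2ccc(OCc3ccccc3)c(OCc3ccccc3)c2)Oc2cc(OCc3ccccc3)ccc12
F4 | step 4 | nona-O-acetate of 9 | CC(=O)Oc1ccc2c(c1)O[C@H](c1ccc(OC(C)=O)c(OC(C)=O)c1)C[C@H]2c1c(OC(C)=O)cc(OC(C)=O)c2c1O[C@H](c1ccc(OC(C)=O)c(OC(C)=O)c1)[C@@H](OC(C)=O)C2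
F5 | step 1 | 4-(benzyloxy)-2-[(tert-butyldimethylsilyl)oxy]benzaldehyde | O=Cc1ccc(OCc2ccccc2)cc1O[Si](C)(C)C(C)(C)C
F6 | step 1 | [5-(benzyloxy)-2-vinylphenoxy](tert-butyl)dimethylsilane | C=Cc1ccc(OCc2ccccc2)cc1O[Si](C)(C)C(C)(C)C
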